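**Strategy.** The depside is not made by acylating a phenol with a 2,6-disubstituted benzoic acid; instead ring A is grown on an ester that already exists. In ring A the carbonyl-bearing C1 lies between pentyl-bearing C6 and oxygen-bearing C2, with a second oxygen on C4. An oct-2-ynoate delivers C1 and C6 with the carbonyl and pentyl group attached, and a 1,1,3-trioxygenated butadiene delivers C2–C5, so one cycloaddition–aromatisation forms the C1–C2 and C5–C6 bonds and the whole benzene ring. The precursor is the oct-2-ynoate ester of the ring-B 4-hydroxyl, with the ring-B 2-hydroxyl and carboxyl both masked as benzyl groups for a single final hydrogenolysis.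

Key step: step 7

Remark: olivetolic acid (2,4-dihydroxy-6-pentylbenzoic acid) is assumed to be purchasable and is used as the ring-B starting material. The target has no stereocentre, and the geometry of the ketene-acetal double bond of the diene has no bearing on the aromatic product.

**Step 1**
Reactants: 1 olivetolic acid (2,4-dihydroxy-6-pentylbenzoic acid); 2 benzyl bromide
Product: 3 benzyl 2,4-dihydroxy-6-pentylbenzoate
Conditions: BnBr (1.05 equiv), KHCO3 (1.1 equiv), DMF, 23 °C
Reagents that add atoms: none
Why: SN2 O-alkylation of the carboxylate; hydrogencarbonate deprotonates only the carboxylic acid, so the phenols stay free and the benzyl ester should form selectively.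

**Step 2**
Reactants: 3 benzyl 2,4-dihydroxy-6-pentylbenzoate
Product: 4 benzyl 2-hydroxy-6-pentyl-4-(triisopropylsilyloxy)benzoate
Conditions: iPr3SiCl (1.1 equiv), imidazole (2.2 equiv), DMF, 0 to 23 °C
Reagents that add atoms: chlorotriisopropylsilane, CC(C)[Si](Cl)(C(C)C)C(C)C
Why: Phenol silylation; the 2-hydroxyl is hydrogen-bonded to the ester carbonyl and flanked by it, so the bulky silyl chloride should take only the open 4-hydroxyl.

**Step 3**
Reactants: 4 benzyl 2-hydroxy-6-pentyl-4-(triisopropylsilyloxy)benzoate; 2 benzyl bromide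
Product: 5 benzyl 2-(benzyloxy)-6-pentyl-4-(triisopropylsilyloxy)benzoate
Conditions: BnBr (1.5 equiv), K2CO3 (2 equiv), acetone, reflux
Reagents that add atoms: none
Why: Williamson etherification of the remaining chelated phenol; the aryl triisopropylsilyl ether and the hindered benzyl ester should tolerate anhydrous carbonate in acetone.

**Step 4**
Reactants: 5 benzyl 2-(benzyloxy)-6-pentyl-4-(triisopropylsilyloxy)benzoate
Product: 6 benzyl 2-(benzyloxy)-4-hydroxy-6-pentylbenzoate
Conditions: Bu4NF (1.1 equiv), AcOH (1.1 equiv), THF, 0 °C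
Reagents that add atoms: none
Why: Fluoride-mediated cleavage of the aryl silyl ether; the acetic acid buffer keeps the medium non-basic, so the benzyl ether and benzyl ester should be untouched.

**Step 5**
Reactants: 6 benzyl 2-(benzyloxy)-4-hydroxy-6-pentylbenzoate; 7 oct-2-ynoic acid
Product: 8 benzyl 2-(benzyloxy)-4-(oct-2-ynoyloxy)-6-pentylbenzoate
Conditions: DCC (1.2 equiv), DMAP (0.1 equiv), CH2Cl2, 0 to 23 °C
Reagents that add atoms: none
Why: Steglich esterification of an unhindered phenol with an unhindered alk-2-ynoic acid, a standard way to aryl alkynoates; the depside ester link is thus made before either ortho substituent of ring A exists.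

**Step 6**
Reactants: 9 methyl (E)-3-methoxybut-2-enoate
Product: 11 (E)-1,3-dimethoxy-1-(trimethylsilyloxy)buta-1,3-diene (Brassard's diene), via lithium (1Z)-1,3-dimethoxybuta-1,3-dien-1-olate 10 (not isolated)
Conditions: LiN(iPr)2 (1.1 equiv), THF, −78 °C; then Me3SiCl (1.2 equiv), −78 to 23 °C; distillation under reduced pressure
Reagents that add atoms: chlorotrimethylsilane, C[Si](C)(C)Cl
Why: Kinetic γ-deprotonation of the vinylogous carbonate gives the extended enolate, which the hard silyl chloride traps on oxygen (silyl ketene acetal formation), the standard preparation of this diene.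

**Step 7**
Reactants: 8 benzyl 2-(benzyloxy)-4-(oct-2-ynoyloxy)-6-pentylbenzoate; 11 (E)-1,3-dimethoxy-1-(trimethylsilyloxy)buta-1,3-diene
Product: 14 benzyl 2-(benzyloxy)-4-(2-hydroxy-4-methoxy-6-pentylbenzoyloxy)-6-pentylbenzoate, via cyclohexa-1,4-diene mixed ketal cycloadduct 12 (not isolated), via ring-A trimethylsilyl ether 13 (not isolated)
Conditions: 11 (3 equiv), toluene, 120 °C, sealed tube; then 1 M HCl, THF, 23 °C
Reagents that add atoms: none
Why: The electron-rich ketene-acetal diene and the electron-poor aryl ynoate should combine in a normal-demand, strongly asynchronous [4+2] cycloaddition: the unsubstituted CH2 terminus of the diene (its most nucleophilic carbon) bonds to the pentyl-bearing β-carbon of the ynoate and the acetal carbon bonds to the α-carbon, giving cyclohexa-1,4-diene 12. A 1,4-elimination of methanol (methoxide from the ketal carbon, hydrogen from the doubly allylic CH2) then aromatises 12 to silyl ether 13, which the acidic work-up hydrolyses to phenol 14. The closest known reaction type is the Diels–Alder benzannulation of 1-alkoxy-1-silyloxy-3-oxygenated butadienes with alk-2-ynoates to give resorcylate esters. Ring A is closed as a six-membered carbocycle by the intermolecular cycloaddition itself, both new bonds (ring-A C1–C2 and C5–C6) being formed in the one operation. No stereocentre has to be controlled, because the only sp3 stereocentre (the ketal carbon of 12) disappears on aromatisation. The step needs regioselectivity, which the polarity match of the diene terminus with the ynoate β-carbon secures, and chemoselectivity, which rests on the aryl ester lowering the alkyne LUMO, on the ring-B O-benzyl group leaving no acidic hydroxyl to consume the silyl ketene acetal, and on the inertness of the hindered benzyl ester.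

**Step 8**
Reactants: 14 benzyl 2-(benzyloxy)-4-(2-hydroxy-4-methoxy-6-pentylbenzoyloxy)-6-pentylbenzoate
Product: 15 benzyl 2-(benzyloxy)-4-(2,4-dimethoxy-6-pentylbenzoyloxy)-6-pentylbenzoate
Conditions: MeI (3 equiv), K2CO3 (2 equiv), acetone, 50 °C
Reagents that add atoms: iodomethane, CI
Why: Williamson methylation of the only free phenol; the depside carbonyl is shielded by two ortho substituents and should survive anhydrous carbonate, as in classical depside methylations.

**Step 9**
Reactants: 15 benzyl 2-(benzyloxy)-4-(2,4-dimethoxy-6-pentylbenzoyloxy)-6-pentylbenzoate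
Product: 16 4-(2,4-dimethoxy-6-pentylbenzoyloxy)-2-hydroxy-6-pentylbenzoic acid (target)
Conditions: H2 (1 atm), Pd/C (palladium on carbon, 10%), EtOAc, 23 °C; concentration without heating
Reagents that add atoms: none
Why: Catalytic hydrogenolysis cleaves both benzylic C–O bonds (ether and ester, two equivalents of toluene) while the aryl ester, methyl ethers and arenes should be inert; avoiding heat prevents decarboxylation of the salicylic acid.

**Compound list**
1 | olivetolic acid (2,4-dihydroxy-6-pentylbenzoic acid) | CCCCCc1cc(O)cc(O)c1C(=O)O | starting material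
2 | benzyl bromide | BrCc1ccccc1 | starting material
3 | benzyl 2,4-dihydroxy-6-pentylbenzoate | CCCCCc1cc(O)cc(O)c1C(=O)OCc1ccccc1 | intermediate
4 | benzyl 2-hydroxy-6-pentyl-4-(triisopropylsilyloxy)benzoate | CCCCCc1cc(O[Si](C(C)C)(C(C)C)C(C)C)cc(O)c1C(=O)OCc1ccccc1 | intermediate
5 | benzyl 2-(benzyloxy)-6-pentyl-4-(triisopropylsilyloxy)benzoate | CCCCCc1cc(O[Si](C(C)C)(C(C)C)C(C)C)cc(OCc2ccccc2)c1C(=O)OCc1ccccc1 | intermediate
6 | benzyl 2-(benzyloxy)-4-hydroxy-6-pentylbenzoate | CCCCCc1cc(O)cc(OCc2ccccc2)c1C(=O)OCc1ccccc1 | intermediate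
7 | oct-2-ynoic acid | CCCCCC#CC(=O)O | starting material
8 | benzyl 2-(benzyloxy)-4-(oct-2-ynoyloxy)-6-pentylbenzoate | CCCCCC#CC(=O)Oc1cc(CCCCC)c(C(=O)OCc2ccccc2)c(OCc2ccccc2)c1 | intermediate
9 | methyl (E)-3-methoxybut-2-enoate | CO/C(C)=C/C(=O)OC | starting material
10 | lithium (1Z)-1,3-dimethoxybuta-1,3-dien-1-olate | C=C(OC)/C=C(\OC)O[Li] | intermediate
11 | (E)-1,3-dimethoxy-1-(trimethylsilyloxy)buta-1,3-diene (Brassard's diene) | C=C(OC)/C=C(\OC)O[Si](C)(C)C | intermediate
12 | benzyl 2-(benzyloxy)-4-{[4,6-dimethoxy-2-pentyl-6-(trimethylsilyloxy)cyclohexa-1,4-dien-1-yl]carbonyloxy}-6-pentylbenzoate (racemic at the ketal carbon) | CCCCCC1=C(C(=O)Oc2cc(CCCCC)c(C(=O)OCc3ccccc3)c(OCc3ccccc3)c2)C(OC)(O[Si](C)(C)C)C=C(OC)C1 | intermediate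
13 | benzyl 2-(benzyloxy)-4-[4-methoxy-6-pentyl-2-(trimethylsilyloxy)benzoyloxy]-6-pentylbenzoate | CCCCCc1cc(OC)cc(O[Si](C)(C)C)c1C(=O)Oc1cc(CCCCC)c(C(=O)OCc2ccccc2)c(OCc2ccccc2)c1 | intermediate
14 | benzyl 2-(benzyloxy)-4-(2-hydroxy-4-methoxy-6-pentylbenzoyloxy)-6-pentylbenzoate | CCCCCc1cc(OC)cc(O)c1C(=O)Oc1cc(CCCCC)c(C(=O)OCc2ccccc2)c(OCc2ccccc2)c1 | intermediate
15 | benzyl 2-(benzyloxy)-4-(2,4-dimethoxy-6-pentylbenzoyloxy)-6-pentylbenzoate | CCCCCc1cc(OC)cc(OC)c1C(=O)Oc1cc(CCCCC)c(C(=O)OCc2ccccc2)c(OCc2ccccc2)c1 | intermediate
16 | 4-(2,4-dimethoxy-6-pentylbenzoyloxy)-2-hydroxy-6-pentylbenzoic acid | CCCCCc1cc(OC(=O)c2c(CCCCC)cc(OC)cc2OC)cc(O)c1C(=O)O | target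

**Step count.** Total: 9 steps. Longest linear sequence: 8 steps (steps 1–5, 7, 8, 9 from olivetolic acid); step 6 is a one-step side branch.

**Steps most likely to fail**

Step 7. The cycloaddition onto a β-alkyl ynoate may be too slow at temperatures the diene tolerates, the diene being lost by silyl migration and oligomerisation; the adduct may also aromatise incompletely or with loss of the wrong oxygen substituent. The fallback sets out from 3 and 6 and returns at 15; it builds ring A separately and makes the depside bond by acylation. Ester 3 is O-methylated twice (MeI, K2CO3, DMF, 50 °C) to benzyl 2,4-dimethoxy-6-pentylbenzoate F1. Hydrogenolysis (H2, Pd/C, EtOAc) gives 2,4-dimethoxy-6-pentylbenzoic acid F2. Trifluoroacetic anhydride in toluene at 0 to 23 °C converts F2 into 2,4-dimethoxy-6-pentylbenzoic trifluoroacetic anhydride F3, which acylates phenol 6 in the same flask to give 15. This is the classical trifluoroacetic anhydride depside coupling, which tolerates 2,6-disubstituted acids because the highly activated mixed anhydride is attacked by an unhindered phenol.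

Step 8. Carbonate or phenoxide may cleave or transesterify the activated aryl ester, or alkylation of the hydrogen-bonded phenol may stall. The fallback sets out from 14 and returns at 15: Mitsunobu etherification with methanol (MeOH, PPh3, diisopropyl azodicarboxylate, THF, 0 to 23 °C). This redox condensation needs no added base, and it passes through no new compound.

Step 3. The silyl group may be lost under the carbonate conditions, followed by benzylation at the 4-oxygen, or alkylation of the chelated 2-hydroxyl may be slow. The fallback sets out from 3 and returns at 6, replacing the silyl ether by a base-stable allyl ether. Selective allylation of the non-chelated 4-hydroxyl (allyl bromide 1.05 equiv, K2CO3, acetone, 23 °C) gives benzyl 2-hydroxy-6-pentyl-4-(prop-2-en-1-yloxy)benzoate F4. Forcing benzylation (BnBr, K2CO3, DMF, 60 °C) gives benzyl 2-(benzyloxy)-6-pentyl-4-(prop-2-en-1-yloxy)benzoate F5. Allyl transfer to morpholine with catalytic Pd(PPh3)4 in THF at 23 °C then frees the 4-hydroxyl and gives 6.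

**Further compounds**
F1 | step 7 | benzyl 2,4-dimethoxy-6-pentylbenzoate | CCCCCc1cc(OC)cc(OC)c1C(=O)OCc1ccccc1
F2 | step 7 | 2,4-dimethoxy-6-pentylbenzoic acid | CCCCCc1cc(OC)cc(OC)c1C(=O)O
F3 | step 7 | 2,4-dimethoxy-6-pentylbenzoic trifluoroacetic anhydride | CCCCCc1cc(OC)cc(OC)c1C(=O)OC(=O)C(F)(F)F
F0 | step 8 | none | none
F4 | step 3 | benzyl 2-hydroxy-6-pentyl-4-(prop-2-en-1-yloxy)benzoate | C=CCOc1cc(O)c(C(=O)OCc2ccccc2)c(CCCCC)c1
F5 | step 3 | benzyl 2-(benzyloxy)-6-pentyl-4-(prop-2-en-1-yloxy)benzoate | C=CCOc1cc(OCc2ccccc2)c(C(=O)OCc2ccccc2)c(CCCCC)c1
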